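The earlier runs and the new flask are calculated for an exercise; the scatter is artificial.

The meeting began from a leftover: the delta run stood at 30.1 % of its free monomer at 4.00 h, while the gamma run, which is the flask asked about followed so far, had come down to 54.0 % at 80.0 min and was still creeping.

all flasks: initiator 5 mol%
- gamma: free monomer 0.050 M (fed, over 2.5 min); the very flask that is asked about, followed so far; the fed solution adds 0.10 times the starting volume
- delta: free monomer 0.10 M (fed, over 2.5 min); run made earlier; the fed solution adds 0.10 times the starting volume
- flask: free monomer 0.050 M (fed, over 2.5 min); the fed solution adds 0.10 times the starting volume; time 6.0 h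

- gamma (time / min: monomer in chains / %, free monomer / %): 6.00: 6.0, 93.7; 8.00: 8.9, 89.8; 12.0: 15.0, 82.6; 20.0: 25.7, 70.1; 30.0: 34.0, 62.3; 50.0: 40.1, 57.0; 80.0: 42.9, 54.0
- delta (time / h: monomer in chains / %, free monomer / %): 0.333: 52.3, 44.2; 0.500: 61.4, 34.6; 0.833: 65.6, 31.0; 1.33: 66.4, 30.9; 2.00: 66.7, 29.8; 3.00: 66.2, 30.1; 4.00: 67.1, 30.1

(each reading ± 0.5 percentage points)

1. average number of monomer units in a chain (chains begun, living or dead) at 6.0 h
2. part of the free monomer that has reacted at 6.0 h

- every charge counts on the volume at the start, and the solution that is fed holds the whole dose
- the average divides the monomer in chains by the number of chains begun, living and dead together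
- the earlier runs do not show the number of chains; that part of a forecast is a guess

I, taking the minutes, proposed the plain proportional case as the zero of the scale: the natural log of charged over remaining free monomer counts how many first-order time constants a flask gets through before it stops, and if each unit of initiator buys a fixed number of them, that count divided by the initiator charge is the same in both runs. The delta readings from 2.00 h on gave 241 M⁻¹, and I called this the stall depth per initiator. Carried to the flask, it put free monomer at 54.8 %, which lies 0.80 percentage points above the last gamma reading, against a scatter of 0.5 points, so my own figure for c was 45.2 %, lower than the forecast's. As no reading counts chains, I offered no figure for dp.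

The forecast gave dp 9 and c 47 %, on the ground that “Active chains are dying instead”.

The flask gave dp 34.3, a factor of 3.81 above the forecast, and c 46.9 %, close to the forecast's.

    free monomer + initiator → living end + monomer in chains (k = 0.470 M⁻¹ min⁻¹)
    free monomer + living end → monomer in chains + living end, rate k2*[living end]*[free monomer] (k = 120 M⁻¹ min⁻¹)
    living end → dead end A (k = 0.120 min⁻¹)
    free monomer + initiator → spent initiator B (k = 1.40 M⁻¹ min⁻¹)

At 6.00 h the flask held 0 % of its initiator against 53 % of its free monomer, and its stall depth per initiator now reads 253 M⁻¹, against the 241 M⁻¹ read from the delta run. The neighbouring flask is charged with 3 mol% of initiator, all else as in the recipe, which is 0.00150 M, and the depth just read on the flask gives it c of 31.6 %. The neighbouring flask itself ended with 69 % of its free monomer, dp 38.6 and c 31.3 %.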